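## Retrosynthetic overview

1. The last C–C bond is C1–C2: an intramolecular Pd/Cu coupling of an S-ethyl thioester with the terminal Z-enyne, and the α′-hydroxy ynone so formed is closed at once by 5-endo-dig attack of the C10 hydroxyl. The ten-membered carbocycle and the 3(2H)-furanone therefore appear together from an open-chain precursor.
2. Before that, the side-chain ester is attached (Yamaguchi) with (S)-2-methylglycidic acid; the epoxide ring comes from (R)-2-methylglycidol.
3. C6–C7 comes from a chromium Barbier coupling of a 3-(bromomethyl)butenolide with (Z)-3-methylpent-2-en-4-ynal. The lactone centre C8 sets C7 and C6, and the butenolide becomes the α-methylene lactone.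
4. C7–C8 and the lactone (first ring) come from an asymmetric Ni/Cr coupling of a C8 aldehyde with a (Z)-β-iodoacrylate, which lactonises in situ.
5. C10 comes from (S)-lactic acid by Seebach alkylation (allyl), then thioester formation and ozonolysis. Ring order: butenolide, then (epoxide brought in), then carbocycle and furanone together.

Assumption: positions carry germacrane numbering (C1–C15), and the enantiomer of the oxazoline–sulfonamide ligand in step 6 is the one that a test reaction shows to give the 8S carbinol.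

## Route

Step 1
Reactants: 1 (S)-lactic acid; 2 pivalaldehyde
Product: 3 (2S,5S)-2-tert-butyl-5-methyl-1,3-dioxolan-4-one
Conditions: TsOH·H2O (cat.), H2SO4 (cat.), pentane, reflux, Dean–Stark; recryst. Et2O/pentane, −78 °C
Reagents that add atoms: none
Why: Acid-catalysed acetalisation (Seebach self-regeneration-of-stereocentres template) gives the thermodynamically favoured cis acetal, so the lactate centre controls the new acetal carbon (2S) and crystallisation removes the trans isomer.

Step 2
Reactants: 3 (2S,5S)-2-tert-butyl-5-methyl-1,3-dioxolan-4-one; 4 allyl bromide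
Product: 6 (2S,5R)-5-allyl-2-tert-butyl-5-methyl-1,3-dioxolan-4-one, via lithium enolate 5 (not isolated)
Conditions: LiN(i-Pr)2 (1.1 equiv), THF, −78 °C; then 4, −78 → −20 °C
Reagents that add atoms: none
Why: Enolate alkylation takes place on the face anti to the tert-butyl group, so allyl replaces the original hydrogen with retention and the quaternary C10 centre is set.

Step 3
Reactants: 6 (2S,5R)-5-allyl-2-tert-butyl-5-methyl-1,3-dioxolan-4-one; 7 ethanethiol
Product: 8 S-ethyl (2R)-2-hydroxy-2-methylpent-4-enethioate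
Conditions: AlMe3 (2 equiv), EtSH (2 equiv), CH2Cl2, 0 °C → rt; then 1 M HCl
Reagents that add atoms: none
Why: Dimethylaluminium ethanethiolate transacylates the lactone-type carbonyl (aluminium thiolate ester-to-thioester exchange) and the released hemiacetal loses pivalaldehyde on work-up, unveiling the tertiary alcohol without touching C10.

Step 4
Reactants: 8 S-ethyl (2R)-2-hydroxy-2-methylpent-4-enethioate
Product: 9 S-ethyl (2R)-2-hydroxy-2-methyl-4-oxobutanethioate
Conditions: O3, CH2Cl2, −78 °C; then PPh3, −78 °C → rt; used crude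
Reagents that add atoms: ozone, [O-][O+]=O
Why: Ozonolysis with reductive work-up cleaves the only alkene to the C8 aldehyde at a temperature where the S-ethyl thioester and the carbinol are inert.

Step 5
Reactants: 10 ethyl propiolate; 11 formaldehyde (as paraformaldehyde)
Product: 12 ethyl (2Z)-2-(hydroxymethyl)-3-iodoprop-2-enoate
Conditions: MgI2 (1.2 equiv), CH2Cl2, 0 °C → rt
Reagents that add atoms: magnesium diiodide, [Mg+2].[I-].[I-]
Why: Iodide adds in conjugate fashion to the propiolate and the magnesium β-iodoallenolate is trapped by formaldehyde (β-iodo Morita–Baylis–Hillman reaction), giving under kinetic control the Z isomer with iodine cis to the ester.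

Step 6
Reactants: 9 S-ethyl (2R)-2-hydroxy-2-methyl-4-oxobutanethioate; 12 ethyl (2Z)-2-(hydroxymethyl)-3-iodoprop-2-enoate
Product: 14 S-ethyl (2R)-2-hydroxy-3-[(2S)-4-(hydroxymethyl)-5-oxo-2,5-dihydrofuran-2-yl]-2-methylpropanethioate, via Z-hydroxy enoate 13 (not isolated)
Conditions: CrCl2 (4 equiv), NiCl2 (2 mol%), Kishi oxazoline–sulfonamide ligand (4.4 equiv), Et3N (4.4 equiv), THF, rt; aq. NH4Cl
Reagents that add atoms: none
Why: Asymmetric Nozaki–Hiyama–Kishi coupling forms the alkenylchromium reagent with retention of geometry and adds it to the aldehyde under ligand control to set C8 (S), and the alkoxide, held cis to the ester by the Z-alkene, lactonises to the butenolide much faster than it can reach the hindered thioester.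

Step 7
Reactants: 14 S-ethyl (2R)-2-hydroxy-3-[(2S)-4-(hydroxymethyl)-5-oxo-2,5-dihydrofuran-2-yl]-2-methylpropanethioate
Product: 15 S-ethyl (2R)-3-[(2S)-4-(bromomethyl)-5-oxo-2,5-dihydrofuran-2-yl]-2-hydroxy-2-methylpropanethioate
Conditions: CBr4 (1.2 equiv), PPh3 (1.25 equiv), CH2Cl2, 0 °C; used promptly
Reagents that add atoms: carbon tetrabromide, BrC(Br)(Br)Br
Why: Appel bromination converts the primary allylic alcohol into the bromide under neutral, base-free conditions, leaving the tertiary alcohol, the thioester and C8 unchanged.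

Step 8
Reactants: 16 (2Z)-3-methylpent-2-en-4-yn-1-ol
Product: 17 (2Z)-3-methylpent-2-en-4-ynal
Conditions: MnO2 (15 equiv), CH2Cl2, rt, dark; used as solution
Reagents that add atoms: none
Why: MnO2 oxidises the allylic alcohol selectively to the enal at room temperature without isomerising the Z-alkene or touching the terminal alkyne.

Step 9
Reactants: 15 S-ethyl (2R)-3-[(2S)-4-(bromomethyl)-5-oxo-2,5-dihydrofuran-2-yl]-2-hydroxy-2-methylpropanethioate; 17 (2Z)-3-methylpent-2-en-4-ynal
Product: 18 S-ethyl (2R)-2-hydroxy-3-{(2S,3S)-3-[(1R,2Z)-1-hydroxy-3-methylpent-2-en-4-yn-1-yl]-4-methylidene-5-oxooxolan-2-yl}-2-methylpropanethioate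
Conditions: CrCl2 (4 equiv), THF, 0 °C → rt; aq. NH4Cl
Reagents that add atoms: none
Why: In this chromium-mediated Barbier (Nozaki–Hiyama type) allylation the ring-locked allylchromium reagent attacks the aldehyde through its ring β-carbon (C7) in a chair transition state, on the face anti to the C8 side chain (trans lactone) and with the anti carbinol at C6, so both new centres are set from C8 while the double bond moves to the exocyclic position.

Step 10
Reactants: 19 (R)-2-methylglycidol
Product: 20 (S)-2-methylglycidic acid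
Conditions: TEMPO (10 mol%), PhI(OAc)2 (2.2 equiv), MeCN/H2O (1:1), 0 °C → rt
Reagents that add atoms: water, O
Why: Nitroxyl-catalysed oxidation takes the primary alcohol through the aldehyde hydrate to the acid without opening the epoxide, and the quaternary centre is untouched (the descriptor changes from R to S by priority rules only).

Step 11
Reactants: 18 S-ethyl (2R)-2-hydroxy-3-{(2S,3S)-3-[(1R,2Z)-1-hydroxy-3-methylpent-2-en-4-yn-1-yl]-4-methylidene-5-oxooxolan-2-yl}-2-methylpropanethioate; 20 (S)-2-methylglycidic acid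
Product: 22 (1R,2Z)-1-{(2S,3R)-2-[(2R)-3-(ethylsulfanyl)-2-hydroxy-2-methyl-3-oxopropyl]-4-methylidene-5-oxooxolan-3-yl}-3-methylpent-2-en-4-yn-1-yl (2S)-2-methyloxirane-2-carboxylate, via mixed anhydride 21 (not isolated)
Conditions: 20, 2,4,6-Cl3C6H2COCl (1.2 equiv), Et3N (2.5 equiv), toluene, 0 °C; then 18, DMAP (1.5 equiv), 0 °C → rt
Reagents that add atoms: none
Why: Yamaguchi esterification through the mixed anhydride acylates the secondary allylic C6 hydroxyl with retention, while the hindered tertiary alcohol next to the thioester does not react.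

Step 12
Reactants: 22 (1R,2Z)-1-{(2S,3R)-2-[(2R)-3-(ethylsulfanyl)-2-hydroxy-2-methyl-3-oxopropyl]-4-methylidene-5-oxooxolan-3-yl}-3-methylpent-2-en-4-yn-1-yl (2S)-2-methyloxirane-2-carboxylate
Product: 24 (6R,7R,8S,10R,4Z)-6-[(2S)-2-methyloxirane-2-carbonyloxy]-1-oxo-3,10-epoxygermacra-2,4,11(13)-trien-8,12-olide (CNP0321429.1), via macrocyclic ynone 23 (not isolated)
Conditions: PdCl2(dppf) (15 mol%), P(2-furyl)3 (40 mol%), CuI (2 equiv), Et3N/DMF (1:5), 50 °C, degassed, syringe-pump addition to 1 mM
Reagents that add atoms: none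
Why: Proposed new method: zerovalent palladium inserts into the C(acyl)–S bond of the thioester, the copper acetylide of the Z-enyne transmetalates and reductive elimination closes the ten-membered α′-hydroxy ynone 23 (the Z-alkene and the trans lactone hold C1 and C2 within reach and CuI traps the thiolate), after which the C10 hydroxyl adds 5-endo-dig to the strained ynone (oxa-Michael) to give the 3(2H)-furanone, so the carbocycle and the furanone form together and no stereocentre is created or disturbed; the closest known chemistry is the intermolecular palladium/copper coupling of S-ethyl thioesters with terminal alkynes to ynones (Fukuyama type), Sonogashira-type macrocyclisation, and base- or metal-promoted cycloisomerisation of α′-hydroxy ynones to 3(2H)-furanones.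

## Compound list

1 | (S)-lactic acid | C[C@H](O)C(=O)O | starting material
2 | pivalaldehyde | CC(C)(C)C=O | starting material
3 | (2S,5S)-2-tert-butyl-5-methyl-1,3-dioxolan-4-one | C[C@@H]1O[C@H](C(C)(C)C)OC1=O | intermediate
4 | allyl bromide | C=CCBr | starting material
5 | lithium (2S)-2-tert-butyl-5-methyl-1,3-dioxol-4-olate | CC1=C([O-])O[C@@H](C(C)(C)C)O1.[Li+] | intermediate
6 | (2S,5R)-5-allyl-2-tert-butyl-5-methyl-1,3-dioxolan-4-one | C[C@]1(CC=C)O[C@H](C(C)(C)C)OC1=O | intermediate
7 | ethanethiol | CCS | starting material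
8 | S-ethyl (2R)-2-hydroxy-2-methylpent-4-enethioate | CCSC(=O)[C@](C)(O)CC=C | intermediate
9 | S-ethyl (2R)-2-hydroxy-2-methyl-4-oxobutanethioate | CCSC(=O)[C@](C)(O)CC=O | intermediate
10 | ethyl propiolate | C#CC(=O)OCC | starting material
11 | formaldehyde (as paraformaldehyde) | C=O | starting material
12 | ethyl (2Z)-2-(hydroxymethyl)-3-iodoprop-2-enoate | OC/C(C(=O)OCC)=C/I | intermediate
13 | ethyl (2Z,4S,6R)-7-(ethylsulfanyl)-4,6-dihydroxy-2-(hydroxymethyl)-6-methyl-7-oxohept-2-enoate | CCSC(=O)[C@](C)(O)C[C@H](O)/C=C(CO)\C(=O)OCC | intermediate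
14 | S-ethyl (2R)-2-hydroxy-3-[(2S)-4-(hydroxymethyl)-5-oxo-2,5-dihydrofuran-2-yl]-2-methylpropanethioate | CCSC(=O)[C@](C)(O)C[C@H]1C=C(CO)C(=O)O1 | intermediate
15 | S-ethyl (2R)-3-[(2S)-4-(bromomethyl)-5-oxo-2,5-dihydrofuran-2-yl]-2-hydroxy-2-methylpropanethioate | CCSC(=O)[C@](C)(O)C[C@H]1C=C(CBr)C(=O)O1 | intermediate
16 | (2Z)-3-methylpent-2-en-4-yn-1-ol | C#C/C(C)=C\CO | starting material
17 | (2Z)-3-methylpent-2-en-4-ynal | C#C/C(C)=C\C=O | intermediate
18 | S-ethyl (2R)-2-hydroxy-3-{(2S,3S)-3-[(1R,2Z)-1-hydroxy-3-methylpent-2-en-4-yn-1-yl]-4-methylidene-5-oxooxolan-2-yl}-2-methylpropanethioate | C=C1C(=O)O[C@@H](C[C@@](C)(O)C(=O)SCC)[C@@H]1[C@H](O)/C=C(C)\C#C | intermediate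
19 | (R)-2-methylglycidol [(2R)-(2-methyloxiran-2-yl)methanol] | OC[C@]1(C)CO1 | starting material
20 | (S)-2-methylglycidic acid [(2S)-2-methyloxirane-2-carboxylic acid] | OC(=O)[C@]1(C)CO1 | intermediate
21 | (2S)-2-methyloxirane-2-carboxylic 2,4,6-trichlorobenzoic anhydride | O=C(OC(=O)[C@]1(C)CO1)c1c(Cl)cc(Cl)cc1Cl | intermediate
22 | (1R,2Z)-1-{(2S,3R)-2-[(2R)-3-(ethylsulfanyl)-2-hydroxy-2-methyl-3-oxopropyl]-4-methylidene-5-oxooxolan-3-yl}-3-methylpent-2-en-4-yn-1-yl (2S)-2-methyloxirane-2-carboxylate | C=C1C(=O)O[C@@H](C[C@@](C)(O)C(=O)SCC)[C@@H]1[C@H](OC(=O)[C@]2(C)CO2)/C=C(C)\C#C | intermediate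
23 | (6R,7R,8S,10R,4Z)-10-hydroxy-6-[(2S)-2-methyloxirane-2-carbonyloxy]-1-oxogermacra-4,11(13)-dien-2-yn-8,12-olide (ten-membered α′-hydroxy ynone) | C=C1C(=O)O[C@H]2C[C@@](C)(O)C(=O)C#C/C(C)=C\[C@@H](OC(=O)[C@]3(C)CO3)[C@H]12 | intermediate
24 | (6R,7R,8S,10R,4Z)-6-[(2S)-2-methyloxirane-2-carbonyloxy]-1-oxo-3,10-epoxygermacra-2,4,11(13)-trien-8,12-olide (CNP0321429.1) | C=C1C(=O)O[C@H]2C[C@@]3(C)OC(=CC3=O)/C(C)=C\[C@@H](OC(=O)[C@]3(C)CO3)[C@H]12 | target

## Step count and weak points

Total steps: 12. Longest linear sequence: 9 (steps 1, 2, 3, 4, 6, 7, 9, 11, 12).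

Most likely to fail:

**Step 12 (macrocyclising thioester–alkyne coupling with furanone closure).** The risks are oligomerisation, strain in the cyclic ynone, ionisation of the allylic C6 ester by palladium, and opening of the epoxide by the iodide released. Fallback, setting out from 15 and coming back at 24: couple 15 with acrolein under the step 9 conditions to give the vinyl carbinol diol F1, and esterify it with 20 as in step 11 to the glycidate ester F2. Then run the thioester–alkyne coupling intermolecularly with 2-methylbut-1-en-3-yne (PdCl2(dppf), P(2-furyl)3, CuI, Et3N, DMF, 50 °C); the acyclic α′-hydroxy ynone F3 cyclises without ring strain to the 5-isopropenyl furanone F4. Ring-closing metathesis of F4 (second-generation Grubbs catalyst, toluene, 80 °C, 1 mM) then forms the C4=C5 bond, Z by ring constraint, and gives 24.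

**Step 6 (asymmetric Ni/Cr coupling and lactonisation).** The risks are ligand control at C8, the stability of aldehyde 9, and attack of the C8 alkoxide on the thioester instead of the ester. Fallback, setting out from 9 and coming back at 15: allylate 9 with ethyl 2-(bromomethyl)acrylate under chromium catalysis (CrCl2 10 mol%, chiral carbazole bis(oxazoline) ligand, Mn, Me3SiCl, THF) to the silyl ether F5. Treat it with TsOH·H2O in CH2Cl2 to give the hydroxy ester F6, which lactonises under the same acid to the α-methylene lactone F7. Brominate F7 with allylic transposition (N-bromosuccinimide, AIBN, PhCF3, 80 °C) to reach 15.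

**Step 9 (chromium Barbier coupling with the enynal).** The risk is the C6 diastereoselectivity, together with the sensitivity of the Z-enynal. Fallback, setting out from 15 and coming back at 22: if the coupling of 15 with 17 gives mainly the C6-epimeric diol F8, esterify F8 with 20 under Mitsunobu conditions (PPh3, diisopropyl azodicarboxylate, toluene, 0 °C), which inverts C6 and gives 22 directly.

## Further compounds

F1 | step 12 | S-ethyl (2R)-2-hydroxy-3-{(2S,3S)-3-[(1R)-1-hydroxyprop-2-en-1-yl]-4-methylidene-5-oxooxolan-2-yl}-2-methylpropanethioate | C=C1C(=O)O[C@@H](C[C@@](C)(O)C(=O)SCC)[C@@H]1[C@H](O)C=C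
F2 | step 12 | (1R)-1-{(2S,3R)-2-[(2R)-3-(ethylsulfanyl)-2-hydroxy-2-methyl-3-oxopropyl]-4-methylidene-5-oxooxolan-3-yl}prop-2-en-1-yl (2S)-2-methyloxirane-2-carboxylate | C=C1C(=O)O[C@@H](C[C@@](C)(O)C(=O)SCC)[C@@H]1[C@H](OC(=O)[C@]2(C)CO2)C=C
F3 | step 12 | (1R)-1-{(2S,3R)-2-[(2R)-2-hydroxy-2,6-dimethyl-3-oxohept-6-en-4-yn-1-yl]-4-methylidene-5-oxooxolan-3-yl}prop-2-en-1-yl (2S)-2-methyloxirane-2-carboxylate | C=C1C(=O)O[C@@H](C[C@@](C)(O)C(=O)C#CC(C)=C)[C@@H]1[C@H](OC(=O)[C@]2(C)CO2)C=C
F4 | step 12 | (1R)-1-{(2S,3R)-2-{[(2R)-2-methyl-3-oxo-5-(prop-1-en-2-yl)-2,3-dihydrofuran-2-yl]methyl}-4-methylidene-5-oxooxolan-3-yl}prop-2-en-1-yl (2S)-2-methyloxirane-2-carboxylate | C=C1C(=O)O[C@@H](C[C@@]2(C)OC(=CC2=O)C(C)=C)[C@@H]1[C@H](OC(=O)[C@]3(C)CO3)C=C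
F5 | step 6 | ethyl (4R,6R)-7-(ethylsulfanyl)-6-hydroxy-6-methyl-2-methylidene-7-oxo-4-[(trimethylsilyl)oxy]heptanoate | CCSC(=O)[C@](C)(O)C[C@H](O[Si](C)(C)C)CC(=C)C(=O)OCC
F6 | step 6 | ethyl (4R,6R)-7-(ethylsulfanyl)-4,6-dihydroxy-6-methyl-2-methylidene-7-oxoheptanoate | CCSC(=O)[C@](C)(O)C[C@H](O)CC(=C)C(=O)OCC
F7 | step 6 | S-ethyl (2R)-2-hydroxy-2-methyl-3-[(2R)-4-methylidene-5-oxooxolan-2-yl]propanethioate | CCSC(=O)[C@](C)(O)C[C@H]1CC(=C)C(=O)O1
F8 | step 9 | S-ethyl (2R)-2-hydroxy-3-{(2S,3S)-3-[(1S,2Z)-1-hydroxy-3-methylpent-2-en-4-yn-1-yl]-4-methylidene-5-oxooxolan-2-yl}-2-methylpropanethioate | C=C1C(=O)O[C@@H](C[C@@](C)(O)C(=O)SCC)[C@@H]1[C@@H](O)/C=C(C)\C#C
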